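**Plan**

- Cuts: the CH2 bridge is taken back to a diarylmethanol and cut at its bond to C8 of the 6-methylflavan (unit B). The aryl ether bond O1–C8a is cut in both flavans, and the C8–CHO bond in the other flavan (unit A). Each C2–C4 chain goes back to a benzaldehyde and acetophenone.
- Enabling feature: in each benzopyran the ring oxygen sits on C8a, the neighbouring C8 carries the bridge carbon, and C7 beyond it carries an oxygen. This O–C8a/C8–C pair is what alkoxide addition to a 7-alkoxy-8,8a-aryne, followed by capture of the C8 aryl anion, leaves behind.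
- Forward, chains: 5-fluororesorcinol (unit A) and a 5-chloro-2-methylresorcinol made from 2,6-dimethoxytoluene (unit B) are formylated, protected (7-O-MOM, 5-O-Me), condensed with acetophenone and reduced to (S)-1-phenyl-3-arylpropan-1-ols.
- Forward, rings: unit A closes its pyran ring through the aryne and is formylated with DMF. Unit B closes its pyran ring through the aryne and adds to that aldehyde in the same flask; ionic hydrogenation and MOM removal finish.
- Stereochemistry: both C2 centres come from asymmetric transfer hydrogenation of the dihydrochalcones. The ring closures form the aryl–O bond and leave the carbinol C–O bond intact, so (S) is carried through.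

Key step: step 14

Assumption: both C2 centres are (S) as read from the SMILES; the diarylmethanol of step 14 is carried on as a mixture of epimers at its carbinol carbon, because that centre is removed in step 15.

**Route**

Step 1
Reactants: 1 5-fluorobenzene-1,3-diol
Product: 3 2-fluoro-4,6-dihydroxybenzaldehyde, via iminium chloride 2 (not isolated)
Conditions: POCl3 (1.2 equiv), DMF (1.5 equiv), MeCN, −15 °C to rt; then H2O, 50 °C
Reagents that add atoms: N,N-dimethylformamide, CN(C)C=O; water, O
Why: Vilsmeier–Haack formylation should attack the ring carbon para to one hydroxyl and ortho to the other, which lies next to fluorine, so the formyl carbon (the later C4) ends up flanked by F and OH.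

Step 2
Reactants: 3 2-fluoro-4,6-dihydroxybenzaldehyde
Product: 5 2-fluoro-6-methoxy-4-(methoxymethoxy)benzaldehyde, via mono-MOM phenol 4 (not isolated)
Conditions: K2CO3 (1.1 equiv), MOMCl (1.05 equiv), acetone, 0 °C to rt; then K2CO3 (2 equiv), MeI (3 equiv), reflux
Reagents that add atoms: chloromethyl methyl ether, COCCl; iodomethane, CI
Why: Williamson etherification in two stages; the para hydroxyl is the more acidic and unhindered one and should take the single equivalent of MOMCl, while the ortho hydroxyl, held in a hydrogen bond to the aldehyde, is methylated only on heating with excess MeI.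

Step 3
Reactants: 5 2-fluoro-6-methoxy-4-(methoxymethoxy)benzaldehyde; 6 acetophenone
Product: 7 (E)-3-[2-fluoro-6-methoxy-4-(methoxymethoxy)phenyl]-1-phenylprop-2-en-1-one
Conditions: KOH (aq.), EtOH, rt
Reagents that add atoms: none
Why: Claisen–Schmidt condensation of a non-enolizable aldehyde with the acetophenone enolate, followed by dehydration to the more stable (E)-enone; no stereocentre is formed.

Step 4
Reactants: 7 (E)-3-[2-fluoro-6-methoxy-4-(methoxymethoxy)phenyl]-1-phenylprop-2-en-1-one
Product: 8 3-[2-fluoro-6-methoxy-4-(methoxymethoxy)phenyl]-1-phenylpropan-1-one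
Conditions: H2 (3 atm), RhCl(PPh3)3 (5 mol%), toluene/EtOH, 40 °C
Reagents that add atoms: none
Why: Homogeneous hydrogenation with RhCl(PPh3)3 should saturate the conjugated C=C and leave the aryl ketone, the aryl fluoride and the MOM acetal untouched.

Step 5
Reactants: 8 3-[2-fluoro-6-methoxy-4-(methoxymethoxy)phenyl]-1-phenylpropan-1-one
Product: 9 (1S)-3-[2-fluoro-6-methoxy-4-(methoxymethoxy)phenyl]-1-phenylpropan-1-ol
Conditions: RuCl[(S,S)-TsDPEN](p-cymene) (1 mol%), HCO2H/Et3N (5:2), EtOAc, 30 °C
Reagents that add atoms: none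
Why: Noyori asymmetric transfer hydrogenation; the (S,S)-TsDPEN ruthenium hydride should deliver hydride to the ketone face that places the phenyl group against the η6-arene, which gives the (S)-carbinol in the same sense as for acetophenone.

Step 6
Reactants: 9 (1S)-3-[2-fluoro-6-methoxy-4-(methoxymethoxy)phenyl]-1-phenylpropan-1-ol
Product: 14 (2S)-5-methoxy-7-(methoxymethoxy)-2-phenylchromane-8-carbaldehyde, via dilithio species 10 (not isolated), via aryne alkoxide 11 (not isolated), via aryllithium 12 (not isolated), via hemiaminal alkoxide 13 (not isolated)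
Conditions: s-BuLi (2.2 equiv), THF, −78 °C, 1 h; warm to 0 °C; recool to −78 °C, DMF (5 equiv), to rt; then H2O
Reagents that add atoms: N,N-dimethylformamide, CN(C)C=O
Why: Anionic aryne cyclization followed by formylation; s-BuLi should remove the O–H and the most acidic ring proton (between F and OMOM), LiF is lost on warming, the tethered alkoxide adds 6-exo to C8a without touching the carbinol C–O bond (so (S) is kept), and the C8 aryllithium between two oxygens is formylated by DMF.

Step 7
Reactants: 15 1,3-dimethoxy-2-methylbenzene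
Product: 17 5-chloro-1,3-dimethoxy-2-methylbenzene, via aryl boronate 16 (not isolated)
Conditions: [Ir(OMe)(cod)]2 (1.5 mol%), 4,4'-di-tert-butyl-2,2'-bipyridine (3 mol%), B2pin2 (0.6 equiv), THF, 80 °C; evaporate; then CuCl2 (3 equiv), MeOH/H2O 1:1, 90 °C
Reagents that add atoms: copper dichloride, Cl[Cu]Cl
Why: Sterically governed iridium-catalyzed C–H borylation should pick the only C–H without an ortho substituent (C5, meta to both methoxy groups), and copper-mediated chlorodeboronation then turns the boronate into the chloride.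

Step 8
Reactants: 17 5-chloro-1,3-dimethoxy-2-methylbenzene
Product: 19 5-chloro-2-methylbenzene-1,3-diol, via aryl borate 18 (not isolated)
Conditions: BBr3 (2.5 equiv), CH2Cl2, −78 °C to rt; then H2O
Reagents that add atoms: none
Why: Lewis-acid cleavage of aryl methyl ethers by BBr3 should free both phenols and leave the aryl chloride intact.

Step 9
Reactants: 19 5-chloro-2-methylbenzene-1,3-diol
Product: 21 6-chloro-2,4-dihydroxy-3-methylbenzaldehyde, via iminium chloride 20 (not isolated)
Conditions: POCl3 (1.2 equiv), DMF (1.5 equiv), MeCN, −15 °C to rt; then H2O, 50 °C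
Reagents that add atoms: N,N-dimethylformamide, CN(C)C=O; water, O
Why: Vilsmeier–Haack formylation; the two open ring positions are equivalent, so only one monoaldehyde can form.

Step 10
Reactants: 21 6-chloro-2,4-dihydroxy-3-methylbenzaldehyde
Product: 23 6-chloro-2-methoxy-4-(methoxymethoxy)-3-methylbenzaldehyde, via mono-MOM phenol 22 (not isolated)
Conditions: K2CO3 (1.1 equiv), MOMCl (1.05 equiv), acetone, 0 °C to rt; then K2CO3 (2 equiv), MeI (3 equiv), reflux
Reagents that add atoms: chloromethyl methyl ether, COCCl; iodomethane, CI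
Why: Williamson etherification in two stages as in step 2; the para hydroxyl should react first with MOMCl, and the hydrogen-bonded ortho hydroxyl is methylated afterwards under forcing conditions.

Step 11
Reactants: 23 6-chloro-2-methoxy-4-(methoxymethoxy)-3-methylbenzaldehyde; 6 acetophenone
Product: 24 (E)-3-[6-chloro-2-methoxy-4-(methoxymethoxy)-3-methylphenyl]-1-phenylprop-2-en-1-one
Conditions: KOH (aq.), EtOH, rt to 40 °C
Reagents that add atoms: none
Why: Claisen–Schmidt condensation as in step 3, giving the (E)-enone; no stereocentre is formed.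

Step 12
Reactants: 24 (E)-3-[6-chloro-2-methoxy-4-(methoxymethoxy)-3-methylphenyl]-1-phenylprop-2-en-1-one
Product: 25 3-[6-chloro-2-methoxy-4-(methoxymethoxy)-3-methylphenyl]-1-phenylpropan-1-one
Conditions: H2 (3 atm), RhCl(PPh3)3 (5 mol%), toluene/EtOH, 40 °C
Reagents that add atoms: none
Why: Homogeneous hydrogenation with RhCl(PPh3)3 should reduce only the C=C and not hydrogenolyze the aryl chloride.

Step 13
Reactants: 25 3-[6-chloro-2-methoxy-4-(methoxymethoxy)-3-methylphenyl]-1-phenylpropan-1-one
Product: 26 (1S)-3-[6-chloro-2-methoxy-4-(methoxymethoxy)-3-methylphenyl]-1-phenylpropan-1-ol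
Conditions: RuCl[(S,S)-TsDPEN](p-cymene) (1 mol%), HCO2H/Et3N (5:2), EtOAc, 30 °C
Reagents that add atoms: none
Why: Noyori asymmetric transfer hydrogenation as in step 5; the (S,S)-catalyst should give the (S)-carbinol.

Step 14
Reactants: 26 (1S)-3-[6-chloro-2-methoxy-4-(methoxymethoxy)-3-methylphenyl]-1-phenylpropan-1-ol; 14 (2S)-5-methoxy-7-(methoxymethoxy)-2-phenylchromane-8-carbaldehyde
Product: 31 [(2S)-5-methoxy-7-(methoxymethoxy)-2-phenylchroman-8-yl][(2S)-5-methoxy-7-(methoxymethoxy)-6-methyl-2-phenylchroman-8-yl]methanol (epimer mixture at the carbinol carbon), via dilithio species 27 (not isolated), via aryne alkoxide 28 (not isolated), via aryllithium 29 (not isolated), via lithium carbinolate 30 (not isolated)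
Conditions: 26 (1.1 equiv), s-BuLi (2.3 equiv), THF (0.03 M), −78 °C, 1 h; warm to 0 °C; recool to −78 °C, 14 (1.0 equiv) in THF, to rt; then H2O
Reagents that add atoms: none
Why: Two equivalents of s-BuLi should convert 26 into the O,C-dilithio species 27, metalated at its only ring C–H (between OMOM and Cl); on warming LiCl is lost to give the 8,8a-aryne 28, the tethered alkoxide adds to C8a, and the C8 aryllithium 29 adds to aldehyde 14. The closest known reaction types are the intramolecular addition of a tethered alkoxide to an aryne made by ortho-metalation and halide loss (the aryne route to chromans) and the capture of the aryl anion from such an anionic aryne cyclization by an external electrophile. The pyran ring closes in the 6-exo-dig mode, the aryne bond lying outside the new ring. The C2 centre of the new ring is not made here: it is the (S)-carbinol of 26, whose C–O bond is never broken, so it is retained; the new carbinol carbon between the arenes is uncontrolled and is removed in step 15. The step needs one metalation site (there is only one aryl C–H), one direction of addition to the aryne (the tether reaches only C8a, and the C7 oxygen also favours attack at the distal carbon with the anion next to it), and capture by carbon in place of protonation (no amine or other proton source is present and 14 has no acidic C–H).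

Step 15
Reactants: 31 [(2S)-5-methoxy-7-(methoxymethoxy)-2-phenylchroman-8-yl][(2S)-5-methoxy-7-(methoxymethoxy)-6-methyl-2-phenylchroman-8-yl]methanol
Product: 33 (2S)-8-{[(2S)-7-hydroxy-5-methoxy-6-methyl-2-phenylchroman-8-yl]methyl}-5-methoxy-2-phenylchroman-7-ol, via bis-MOM diarylmethane 32 (not isolated)
Conditions: Et3SiH (4 equiv), CF3CO2H (10 equiv), CH2Cl2, −20 °C; then MeOH, HCl (about 1 M), 40 °C
Reagents that add atoms: none
Why: Ionic hydrogenation; the diarylmethyl cation, stabilized by two 2,4,6-trioxygenated rings, should form with acid and be reduced by Et3SiH, and acid methanolysis then removes both MOM acetals as dimethoxymethane without touching the C2 centres.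

**Compound list**

1 | 5-fluorobenzene-1,3-diol (5-fluororesorcinol) | Oc1cc(O)cc(F)c1 | starting material
2 | (2-fluoro-4,6-dihydroxybenzylidene)dimethylammonium chloride | C[N+](C)=Cc1c(O)cc(O)cc1F.[Cl-] | intermediate (not isolated)
3 | 2-fluoro-4,6-dihydroxybenzaldehyde | O=Cc1c(O)cc(O)cc1F | intermediate
4 | 2-fluoro-6-hydroxy-4-(methoxymethoxy)benzaldehyde | O=Cc1c(O)cc(OCOC)cc1F | intermediate (not isolated)
5 | 2-fluoro-6-methoxy-4-(methoxymethoxy)benzaldehyde | O=Cc1c(OC)cc(OCOC)cc1F | intermediate
6 | acetophenone | CC(=O)c1ccccc1 | starting material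
7 | (E)-3-[2-fluoro-6-methoxy-4-(methoxymethoxy)phenyl]-1-phenylprop-2-en-1-one | O=C(/C=C/c1c(OC)cc(OCOC)cc1F)c1ccccc1 | intermediate
8 | 3-[2-fluoro-6-methoxy-4-(methoxymethoxy)phenyl]-1-phenylpropan-1-one | O=C(CCc1c(OC)cc(OCOC)cc1F)c1ccccc1 | intermediate
9 | (1S)-3-[2-fluoro-6-methoxy-4-(methoxymethoxy)phenyl]-1-phenylpropan-1-ol | COCOc1cc(F)c(CC[C@H](O)c2ccccc2)c(OC)c1 | intermediate
10 | lithium (1S)-3-[2-fluoro-3-lithio-6-methoxy-4-(methoxymethoxy)phenyl]-1-phenylpropan-1-olate | COCOc1cc(OC)c(CC[C@H](O[Li])c2ccccc2)c(F)c1[Li] | intermediate (not isolated)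
11 | lithium (1S)-3-[2,3-didehydro-6-methoxy-4-(methoxymethoxy)phenyl]-1-phenylpropan-1-olate (8,8a-aryne) | COCOC1=CC(OC)=C(CC[C@H](O[Li])c2ccccc2)C#C1 | intermediate (not isolated)
12 | [(2S)-5-methoxy-7-(methoxymethoxy)-2-phenylchroman-8-yl]lithium | COCOc1cc(OC)c2c(c1[Li])O[C@H](c1ccccc1)CC2 | intermediate (not isolated)
13 | lithium (dimethylamino)[(2S)-5-methoxy-7-(methoxymethoxy)-2-phenylchroman-8-yl]methanolate | COCOc1cc(OC)c2c(c1C(O[Li])N(C)C)O[C@H](c1ccccc1)CC2 | intermediate (not isolated)
14 | (2S)-5-methoxy-7-(methoxymethoxy)-2-phenylchromane-8-carbaldehyde | COCOc1cc(OC)c2c(c1C=O)O[C@H](c1ccccc1)CC2 | intermediate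
15 | 1,3-dimethoxy-2-methylbenzene (2,6-dimethoxytoluene) | COc1cccc(OC)c1C | starting material
16 | 2-(3,5-dimethoxy-4-methylphenyl)-4,4,5,5-tetramethyl-1,3,2-dioxaborolane | COc1cc(B2OC(C)(C)C(C)(C)O2)cc(OC)c1C | intermediate (not isolated)
17 | 5-chloro-1,3-dimethoxy-2-methylbenzene | COc1cc(Cl)cc(OC)c1C | intermediate
18 | 1,3-bis(dibromoboryloxy)-5-chloro-2-methylbenzene | Cc1c(OB(Br)Br)cc(Cl)cc1OB(Br)Br | intermediate (not isolated)
19 | 5-chloro-2-methylbenzene-1,3-diol | Cc1c(O)cc(Cl)cc1O | intermediate
20 | (6-chloro-2,4-dihydroxy-3-methylbenzylidene)dimethylammonium chloride | C[N+](C)=Cc1c(O)c(C)c(O)cc1Cl.[Cl-] | intermediate (not isolated)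
21 | 6-chloro-2,4-dihydroxy-3-methylbenzaldehyde | O=Cc1c(O)c(C)c(O)cc1Cl | intermediate
22 | 6-chloro-2-hydroxy-4-(methoxymethoxy)-3-methylbenzaldehyde | O=Cc1c(O)c(C)c(OCOC)cc1Cl | intermediate (not isolated)
23 | 6-chloro-2-methoxy-4-(methoxymethoxy)-3-methylbenzaldehyde | O=Cc1c(OC)c(C)c(OCOC)cc1Cl | intermediate
24 | (E)-3-[6-chloro-2-methoxy-4-(methoxymethoxy)-3-methylphenyl]-1-phenylprop-2-en-1-one | O=C(/C=C/c1c(OC)c(C)c(OCOC)cc1Cl)c1ccccc1 | intermediate
25 | 3-[6-chloro-2-methoxy-4-(methoxymethoxy)-3-methylphenyl]-1-phenylpropan-1-one | O=C(CCc1c(OC)c(C)c(OCOC)cc1Cl)c1ccccc1 | intermediate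
26 | (1S)-3-[6-chloro-2-methoxy-4-(methoxymethoxy)-3-methylphenyl]-1-phenylpropan-1-ol | COCOc1cc(Cl)c(CC[C@H](O)c2ccccc2)c(OC)c1C | intermediate
27 | lithium (1S)-3-[6-chloro-5-lithio-2-methoxy-4-(methoxymethoxy)-3-methylphenyl]-1-phenylpropan-1-olate | COCOc1c(C)c(OC)c(CC[C@H](O[Li])c2ccccc2)c(Cl)c1[Li] | intermediate (not isolated)
28 | lithium (1S)-3-[5,6-didehydro-2-methoxy-4-(methoxymethoxy)-3-methylphenyl]-1-phenylpropan-1-olate (8,8a-aryne) | COCOC1=C(C)C(OC)=C(CC[C@H](O[Li])c2ccccc2)C#C1 | intermediate (not isolated)
29 | [(2S)-5-methoxy-7-(methoxymethoxy)-6-methyl-2-phenylchroman-8-yl]lithium | COCOc1c(C)c(OC)c2c(c1[Li])O[C@H](c1ccccc1)CC2 | intermediate (not isolated)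
30 | lithium [(2S)-5-methoxy-7-(methoxymethoxy)-2-phenylchroman-8-yl][(2S)-5-methoxy-7-(methoxymethoxy)-6-methyl-2-phenylchroman-8-yl]methanolate | COCOc1cc(OC)c2c(c1C(O[Li])c1c(OCOC)c(C)c(OC)c3c1O[C@H](c1ccccc1)CC3)O[C@H](c1ccccc1)CC2 | intermediate (not isolated)
31 | [(2S)-5-methoxy-7-(methoxymethoxy)-2-phenylchroman-8-yl][(2S)-5-methoxy-7-(methoxymethoxy)-6-methyl-2-phenylchroman-8-yl]methanol (epimer mixture at the carbinol carbon) | COCOc1cc(OC)c2c(c1C(O)c1c(OCOC)c(C)c(OC)c3c1O[C@H](c1ccccc1)CC3)O[C@H](c1ccccc1)CC2 | intermediate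
32 | (2S)-5-methoxy-8-{[(2S)-5-methoxy-7-(methoxymethoxy)-6-methyl-2-phenylchroman-8-yl]methyl}-7-(methoxymethoxy)-2-phenylchromane | COCOc1cc(OC)c2c(c1Cc1c(OCOC)c(C)c(OC)c3c1O[C@H](c1ccccc1)CC3)O[C@H](c1ccccc1)CC2 | intermediate (not isolated)
33 | (2S)-8-{[(2S)-7-hydroxy-5-methoxy-6-methyl-2-phenylchroman-8-yl]methyl}-5-methoxy-2-phenylchroman-7-ol | COc1cc(O)c(Cc2c(O)c(C)c(OC)c3c2O[C@H](c2ccccc2)CC3)c2c1CC[C@@H](c1ccccc1)O2 | target

**Step count and risks**

Total step count: 15. Longest linear sequence: 9 steps (steps 7 to 15, from 15 to 33); the unit A branch (steps 1 to 6) enters at step 14.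

Steps most likely to fail:

1. Step 14. The aryne may be consumed by intermolecular addition of s-BuLi or of a second aryllithium before the aggregated lithium alkoxide closes the ring, or the aryl anion may be protonated or add too slowly to the hindered aldehyde. In the fallback, ring closure and metalation are separated. Starting from 26, a palladium-catalyzed intramolecular C–O coupling (Buchwald–Hartwig etherification; Pd(OAc)2, 2-(di-tert-butylphosphino)-1,1'-binaphthyl, Cs2CO3, toluene, 80 °C) should close the pyran ring at the aryl chloride with retention at the carbinol carbon and give (2S)-5-methoxy-7-(methoxymethoxy)-6-methyl-2-phenylchromane F1. This flavan has a single aryl C–H, at C8 between the MOM ether and the ring oxygen, so directed ortho-metalation (s-BuLi, TMEDA, THF, −78 °C) should give aryllithium 29. The route is rejoined at 29, before the addition of 14.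

2. Step 6. Deprotonation may take place at the ring C–H between the two ether oxygens in place of the one next to fluorine, so that no aryne forms and formylation goes to the wrong carbon of uncyclized material. In the fallback, the metalation site is fixed by a halogen. Starting from 9, electrophilic bromination (NBS, MeCN, 0 °C) is expected to go para to the methoxy group and ortho to the MOM ether, that is between F and OMOM, giving (1S)-3-[3-bromo-2-fluoro-6-methoxy-4-(methoxymethoxy)phenyl]-1-phenylpropan-1-ol F2. n-BuLi (1 equiv) and then t-BuLi (2 equiv) in THF at −78 °C should convert it, by O–H deprotonation and bromine–lithium exchange, into the dilithio species 10. The route is rejoined at 10.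

3. Step 15. The methoxymethyl cation set free from the acetals may alkylate the electron-rich rings, or acid may cleave or scramble the diarylmethane. In the fallback, the carbinol oxygen is removed by a radical path and the acetals by thiol-assisted cleavage. Starting from 31, NaH, CS2 and then MeI in THF should give O-{[(2S)-5-methoxy-7-(methoxymethoxy)-2-phenylchroman-8-yl][(2S)-5-methoxy-7-(methoxymethoxy)-6-methyl-2-phenylchroman-8-yl]methyl} S-methyl carbonodithioate F3. Bu3SnH and AIBN in toluene at 90 °C (Barton–McCombie deoxygenation) should give the bis-MOM diarylmethane 32, which is isolated here. ZnBr2 and propane-1-thiol in CH2Cl2 at 0 °C should then remove both MOM groups, the thiol taking up the methoxymethyl unit, and give the target 33.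

Further compounds
F1 | step 14 | (2S)-5-methoxy-7-(methoxymethoxy)-6-methyl-2-phenylchromane | COCOc1c(C)c(OC)c2c(c1)O[C@H](c1ccccc1)CC2
F2 | step 6 | (1S)-3-[3-bromo-2-fluoro-6-methoxy-4-(methoxymethoxy)phenyl]-1-phenylpropan-1-ol | COCOc1cc(OC)c(CC[C@H](O)c2ccccc2)c(F)c1Br
F3 | step 15 | O-{[(2S)-5-methoxy-7-(methoxymethoxy)-2-phenylchroman-8-yl][(2S)-5-methoxy-7-(methoxymethoxy)-6-methyl-2-phenylchroman-8-yl]methyl} S-methyl carbonodithioate | COCOc1cc(OC)c2c(c1C(OC(=S)SC)c1c(OCOC)c(C)c(OC)c3c1O[C@H](c1ccccc1)CC3)O[C@H](c1ccccc1)CC2
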